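**Plan**
1. Retrosynthesis: ring A is cut at C1–C10 (the last ring bond made), then at C4–C5 (Michael addition) and C10–C20 (formylation); ring D at C8–C15 (allylsilane addition); ring B at C9–C10 and C6–C8 (Dieckmann, Stobbe).
2. Forward: ring C (cyclohexenone) → ring B → ring D → C20 → C19/C4–C1 chain → ring A → C18 methyl, 3β-OH, deprotection.
3. Enabling feature: the C10=C5 bond of ring B holds the C20 formyl group and the C4 side chain cis, so the enolised 3-oxopent-4-enoate completes a hexatriene C10=C5–C4=C3–C2=C1 (and the oxatriene O=C20–C10=C5–C4=C3) whose thermal closure joins C1 to C10.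
4. Stereochemistry: C13 from the [Rh(OH)(cod)]2/(R)-BINAP conjugate addition; C8 relayed by the allylsilane tether; C9 and C6 by equilibration (C6 stays epimerisable and should finally rest trans to the C5 substituent); C10 by closure on the β face of ring B, away from ring C; C5, C4 and C3 then follow from the axial C10 substituent and the size of the hydride.

Key step: step 12

Remark: positions are given in gibberellane numbering (C1 to C20) and α/β refer to the usual gibberellin drawing; the target is written in its open 20-oxo 19-acid form, which may equilibrate with the 19,20-lactol.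

**Step 1**
Reactants: 1 (2-bromoallyl)trimethylsilane
Product: 2 trimethyl[2-(pinacolatoboryl)prop-2-en-1-yl]silane
Conditions: B2pin2, PdCl2(PPh3)2 (3 mol %), PPh3, KOPh, toluene, 50 °C
Reagents that add atoms: bis(pinacolato)diboron, CC1(C)OB(OC1(C)C)B1OC(C)(C)C(C)(C)O1
Why: Miyaura borylation of a 1-alkenyl bromide under phenoxide conditions should give the alkenyl boronate and leave the allylsilane intact.

**Step 2**
Reactants: 2 trimethyl[2-(pinacolatoboryl)prop-2-en-1-yl]silane, 3 cyclohex-2-en-1-one
Product: 4 (3R)-3-[3-(trimethylsilyl)prop-1-en-2-yl]cyclohexan-1-one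
Conditions: [Rh(OH)(cod)]2 (1.5 mol %), (R)-BINAP (3.3 mol %), aq KOH (10 mol %), dioxane, 60 °C
Reagents that add atoms: none
Why: Hayashi–Miyaura asymmetric conjugate addition with [Rh(OH)(cod)]2 and (R)-BINAP, which should give the (R) ketone (C13) by analogy with aryl and alkenyl boron additions to cyclohexenone.

**Step 3**
Reactants: 4 (3R)-3-[3-(trimethylsilyl)prop-1-en-2-yl]cyclohexan-1-one, 5 dimethyl succinate
Product: 6 Stobbe half ester
Conditions: KOt-Bu, t-BuOH, reflux; then 1 M HCl
Reagents that add atoms: none
Why: Stobbe condensation attaches C6 (with C7, C5, C10) to the carbonyl carbon C8 through the lactone and ring-opening pathway, so no regiochemical choice arises at this stage.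

**Step 4**
Reactants: 6 Stobbe half ester
Product: 7 dimethyl alkylidenesuccinate
Conditions: MeI, K2CO3, DMF, 25 °C
Reagents that add atoms: iodomethane, CI
Why: carboxylate O-alkylation gives the diester needed for the ring closure.

**Step 5**
Reactants: 7 dimethyl alkylidenesuccinate
Product: 8 bicyclic enone ester
Conditions: KOt-Bu (2.2 equiv), THF, 0 → 25 °C; AcOH
Reagents that add atoms: none
Why: vinylogous Dieckmann condensation, in which the γ-dienolate (alkene isomers equilibrating through it) acylates at the unhindered ring carbon C9 rather than at C14 next to the C13 substituent, and the product is drawn forward as its stabilised enolate, giving ring B with the C10 ketone and C9=C8.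

**Step 6**
Reactants: 8 bicyclic enone ester
Product: 9 BCD keto ester
Conditions: TiCl4 (1.1 equiv), CH2Cl2, −78 °C; aq NaHCO3; then DBU (cat.), CH2Cl2, 25 °C
Reagents that add atoms: none
Why: intramolecular Hosomi–Sakurai conjugate allylation, in which the C13-tethered allylsilane can reach C8 only on its own face, fixing quaternary C8 and closing ring D with the 16-methylene; equilibration of the epimerisable C9 and C6 should give the cis B/C fusion and the 6β ester.

**Step 7**
Reactants: 9 BCD keto ester
Product: 10 BCD enol triflate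
Conditions: KN(SiMe3)2, THF, −78 °C; PhNTf2
Reagents that add atoms: N-phenylbis(trifluoromethanesulfonimide), O=S(=O)(N(c1ccccc1)S(=O)(=O)C(F)(F)F)C(F)(F)F
Why: kinetic enolisation toward the C5 methylene (not the ring-fusion hydrogen on C9) and O-triflation give the C10=C5 enol triflate.

**Step 8**
Reactants: 10 BCD enol triflate
Product: 11 BCD enal
Conditions: Pd(PPh3)4 (5 mol %), CO (1 atm), Bu3SnH (slow addition), THF, 50 °C
Reagents that add atoms: carbon monoxide, [C-]#[O+]
Why: Pd(PPh3)4-catalysed reductive carbonylation of the alkenyl triflate installs C20 as the conjugated aldehyde without touching the isolated alkene.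

**Step 9**
Reactants: 12 methyl acetoacetate, 13 chloromethyl phenyl sulfide
Product: 14 methyl 3-oxo-5-(phenylsulfanyl)pentanoate
Conditions: NaH, THF, 0 °C; n-BuLi, −20 °C; then 13; 1 M HCl
Reagents that add atoms: none
Why: γ-alkylation of the acetoacetate dianion gives a stable, masked 3-oxopent-4-enoate carrying C19, C4, C3, C2 and C1.

**Step 10**
Reactants: 11 BCD enal, 14 methyl 3-oxo-5-(phenylsulfanyl)pentanoate
Product: 15 Michael adduct
Conditions: DBU (10 mol %), CH2Cl2, 0 → 25 °C
Reagents that add atoms: none
Why: base-catalysed Michael addition of the β-keto ester to C5 of the enal forms the C4–C5 bond; C4, C5 and C10 all become sp2 before the key step, so no selectivity is required here.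

**Step 11**
Reactants: 15 Michael adduct
Product: 18 alkylidene keto ester sulfoxide, via α-phenylselanyl keto ester 16 (not isolated), via selenoxide sulfoxide 17 (not isolated)
Conditions: PhSeCl, pyridine, CH2Cl2, 0 °C; then NaIO4 (3 equiv), NaHCO3, THF/MeOH/H2O, 0 → 25 °C
Reagents that add atoms: sodium periodate, [Na+].[O-]I(=O)(=O)=O
Why: α-selenation of the enolised β-keto ester (faster than addition to the 16-methylene) and selenoxide syn-elimination, for which the hydrogen on C5 is the only β-hydrogen, give the C4=C5 alkylidene, while the sulfide is oxidised to a sulfoxide that eliminates only on heating.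

**Step 12**
Reactants: 18 alkylidene keto ester sulfoxide
Product: 21 ring A enone aldehyde, via trienol enal 19 (not isolated), via 2H-pyranol 20 (not isolated)
Conditions: toluene (degassed), NaHCO3 (solid), 110 °C
Reagents that add atoms: none
Why: Proposed new method: thermal syn-elimination of the sulfoxide unveils the vinyl ketone, whose hydrogen-bonded enol 19 is both a (Z)-hexatriene (C10=C5–C4=C3–C2=C1, the enol hydrogen bond to the ester holding C2 cis to C5) and a 1-oxatriene locked by ring B (O=C20–C10=C5–C4=C3). It should close either directly by disrotatory 6π-electrocyclisation or through the reversibly formed 2H-pyranol 20 by a [3,3] shift of its C10=C20–O–C3–C2=C1 unit, both paths making the C1–C10 bond and, after ketonisation at C2, enone 21. The closest known types are the oxa-6π closure of cis-dienones to 2H-pyrans, the Claisen ring contraction of 2-vinyl dihydropyrans to cyclohexene carbaldehydes, and thermal triene electrocyclisation. Ring A is closed in a six-electron thermal process (6π disrotatory, or boat-like [3,3] across the pyran), and the only new stereocentre, quaternary C10, is set by π-facial choice: C1 should arrive on the β face of ring B because the α face is covered by C11 on the adjacent C9 and by C14 of ring C. Since enol geometries, the C3 hemiketal epimers and the C6 epimers interconvert under the conditions, all isomers should funnel into one C10 configuration. The step needs β-face selectivity and C–C rather than only C–O closure; the cis-fused BCD core secures the first and the reversibility of pyran formation against irreversible C–C bond formation secures the second.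

**Step 13**
Reactants: 21 ring A enone aldehyde
Product: 22 C20 dimethyl acetal
Conditions: HC(OMe)3, CeCl3·7H2O (10 mol %), MeOH, 25 °C
Reagents that add atoms: trimethyl orthoformate, COC(OC)OC
Why: CeCl3-catalysed acetalisation is selective for the aldehyde over the conjugated ketone and masks C20 for the two hydride steps.

**Step 14**
Reactants: 22 C20 dimethyl acetal
Product: 23 4-methyl 3-ketone
Conditions: LiBH(s-Bu)3 (1.05 equiv), THF, −78 °C; then MeI, DMPU, −78 → 0 °C
Reagents that add atoms: iodomethane, CI
Why: conjugate reduction with enolate trapping (reductive alkylation), in which hydride should add axially to C5 anti to the axial C10 substituent (5β-H, trans A/B) and MeI should alkylate the enolate anti to the same group (4β-Me, 4α-CO2Me).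

**Step 15**
Reactants: 23 4-methyl 3-ketone
Product: 24 3β-alcohol acetal
Conditions: KBH(s-Bu)3, THF, −78 °C; H2O
Reagents that add atoms: none
Why: the bulky trialkylborohydride should attack the 4,4-disubstituted 3-ketone from the equatorial (α) side to give the axial 3β-alcohol, leaving esters and acetal untouched.

**Step 16**
Reactants: 24 3β-alcohol acetal
Product: 25 dimethyl ester of the target
Conditions: 1 M HCl, THF, 0 → 25 °C
Reagents that add atoms: water, O
Why: mild acetal hydrolysis releases the C20 aldehyde under conditions the 16-methylene should tolerate.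

**Step 17**
Reactants: 25 dimethyl ester of the target
Product: 26 the target gibberellin, 3β-hydroxy-20-oxogibberell-16-ene-7,19-dioic acid
Conditions: LiOH (aq), THF/MeOH, 0 → 25 °C; then HCl to pH 3
Reagents that add atoms: lithium hydroxide, [Li+].[OH-]
Why: saponification of both methyl esters, the hindered C19 ester being assisted by the neighbouring C20 aldehyde (attack through its hydrate), with low temperature to limit retro-aldol opening at C3–C4.

**Compound list**
1 | (2-bromoallyl)trimethylsilane | C[Si](C)(C)CC(Br)=C | starting material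
2 | trimethyl[2-(4,4,5,5-tetramethyl-1,3,2-dioxaborolan-2-yl)prop-2-en-1-yl]silane | C[Si](C)(C)CC(=C)B1OC(C)(C)C(C)(C)O1 | intermediate
3 | cyclohex-2-en-1-one | O=C1C=CCCC1 | starting material
4 | (3R)-3-[3-(trimethylsilyl)prop-1-en-2-yl]cyclohexan-1-one | O=C1C[C@H](C(=C)C[Si](C)(C)C)CCC1 | intermediate
5 | dimethyl succinate | COC(=O)CCC(=O)OC | starting material
6 | 3-(methoxycarbonyl)-3-{(3R)-3-[3-(trimethylsilyl)prop-1-en-2-yl]cyclohexylidene}propanoic acid (alkene isomers) | OC(=O)CC(C(=O)OC)=C1C[C@H](C(=C)C[Si](C)(C)C)CCC1 | intermediate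
7 | dimethyl 2-{(3R)-3-[3-(trimethylsilyl)prop-1-en-2-yl]cyclohexylidene}butanedioate (alkene isomers) | COC(=O)CC(C(=O)OC)=C1C[C@H](C(=C)C[Si](C)(C)C)CCC1 | intermediate
8 | methyl (6R)-3-oxo-6-[3-(trimethylsilyl)prop-1-en-2-yl]-2,3,4,5,6,7-hexahydro-1H-indene-1-carboxylate (epimers at the ester-bearing carbon) | COC(=O)C1CC(=O)C2=C1C[C@H](C(=C)C[Si](C)(C)C)CC2 | intermediate
9 | BCD keto ester: C10 ketone, C5 methylene, 6β-CO2Me, 9β-H, 16-methylene | C=C1C[C@]23C[C@H]1CC[C@H]2C(=O)C[C@@H]3C(=O)OC | intermediate
10 | BCD enol triflate: triflyloxy group on C10, C10=C5 | C=C1C[C@]23C[C@H]1CC[C@H]2C(OS(=O)(=O)C(F)(F)F)=C[C@@H]3C(=O)OC | intermediate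
11 | BCD enal: C20 formyl on C10, C10=C5 | C=C1C[C@]23C[C@H]1CC[C@H]2C(C=O)=C[C@@H]3C(=O)OC | intermediate
12 | methyl acetoacetate | CC(=O)CC(=O)OC | starting material
13 | chloromethyl phenyl sulfide | ClCSc1ccccc1 | starting material
14 | methyl 3-oxo-5-(phenylsulfanyl)pentanoate | COC(=O)CC(=O)CCSc1ccccc1 | intermediate
15 | Michael adduct: C5 bears CH(CO2Me)C(=O)CH2CH2SPh, C10 bears CHO (epimers at C4, C5 and C10) | C=C1C[C@]23C[C@H]1CC[C@H]2C(C=O)C(C(C(=O)OC)C(=O)CCSc4ccccc4)[C@@H]3C(=O)OC | intermediate
16 | C4 phenylselanyl derivative of 15 | C=C1C[C@]23C[C@H]1CC[C@H]2C(C=O)C(C(C(=O)OC)([Se]c4ccccc4)C(=O)CCSc5ccccc5)[C@@H]3C(=O)OC | intermediate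
17 | selenoxide sulfoxide of 16 | C=C1C[C@]23C[C@H]1CC[C@H]2C(C=O)C(C(C(=O)OC)([Se](=O)c4ccccc4)C(=O)CCS(=O)c5ccccc5)[C@@H]3C(=O)OC | intermediate
18 | alkylidene keto ester sulfoxide: C4=C5, 3-oxo, phenylsulfinyl on C1 (alkene isomers; tautomeric with its dienol) | C=C1C[C@]23C[C@H]1CC[C@H]2C(C=O)C(=C(C(=O)OC)C(=O)CCS(=O)c4ccccc4)[C@@H]3C(=O)OC | intermediate
19 | trienol enal: C20 formyl, C10=C5, C4=C3(OH), C2=C1 | C=C1C[C@]23C[C@H]1CC[C@H]2C(C=O)=C(C(C(=O)OC)=C(O)C=C)[C@@H]3C(=O)OC | intermediate
20 | 2H-pyranol: ring O–C20=C10–C5=C4–C3(OH)(vinyl) fused to ring B | C=C1C[C@]23C[C@H]1CC[C@H]2C4=COC(O)(C=C)C(C(=O)OC)=C4[C@@H]3C(=O)OC | intermediate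
21 | dimethyl 3,20-dioxo-18-norgibberella-4,16-diene-7,19-dioate (ring A enone aldehyde) | C=C1C[C@]23C[C@H]1CC[C@H]2[C@]1(C=O)CCC(=O)C(C(=O)OC)=C1[C@@H]3C(=O)OC | intermediate
22 | dimethyl 20,20-dimethoxy-3-oxo-18-norgibberella-4,16-diene-7,19-dioate (20,20-dimethyl acetal of 21) | C=C1C[C@]23C[C@H]1CC[C@H]2[C@]1(C(OC)OC)CCC(=O)C(C(=O)OC)=C1[C@@H]3C(=O)OC | intermediate
23 | dimethyl 20,20-dimethoxy-3-oxogibberell-16-ene-7,19-dioate (4β-Me, 5β-H) | C=C1C[C@]23C[C@H]1CC[C@H]2[C@]1(C(OC)OC)CCC(=O)[C@@](C)(C(=O)OC)[C@H]1[C@@H]3C(=O)OC | intermediate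
24 | dimethyl 3β-hydroxy-20,20-dimethoxygibberell-16-ene-7,19-dioate | C=C1C[C@]23C[C@H]1CC[C@H]2[C@]1(C(OC)OC)CC[C@H](O)[C@@](C)(C(=O)OC)[C@H]1[C@@H]3C(=O)OC | intermediate
25 | dimethyl 3β-hydroxy-20-oxogibberell-16-ene-7,19-dioate (dimethyl ester of the target) | C=C1C[C@]23C[C@H]1CC[C@H]2[C@]1(C=O)CC[C@H](O)[C@@](C)(C(=O)OC)[C@H]1[C@@H]3C(=O)OC | intermediate
26 | 3β-hydroxy-20-oxogibberell-16-ene-7,19-dioic acid (the target gibberellin) | C=C1C[C@]23C[C@H]1CC[C@H]2[C@]1(C=O)CC[C@H](O)[C@@](C)(C(=O)O)[C@H]1[C@@H]3C(=O)O | target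

**Totals**
Total step count: 17. Longest linear sequence: 16 steps (steps 1–8 and 10–17; step 9 is a one-step side branch).

**Steps most likely to fail**

Step 12 (key step). The released vinyl ketone may oligomerise, or closure may stall at reversible C–O ring formation or occur on the α face. The fallback uses known chemistry and sets out from 15. Oxidation with NaIO4 should give the sulfoxide of the Michael adduct F1, and thermolysis (toluene, 110 °C) the vinyl ketone F2. Cs2CO3 in CH2Cl2 should then close ring A by a Robinson-type intramolecular Michael addition of the aldehyde enolate, cis to the C5 side chain, to give the saturated cis-fused keto aldehyde F3. α-Selenation (PhSeCl, pyridine) and H2O2 oxidation with syn-elimination should introduce the 4(5)-double bond and return to the route at 21. This fallback depends on the Michael step having placed the side chain on the β face at C5.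

Step 5. The γ-dienolate may acylate at C14 instead of C9, or intermolecular Claisen condensation may outrun ring closure. The fallback sets out from 4. Thermodynamic carbomethoxylation (NaH, dimethyl carbonate) at the unhindered C9 should give the β-keto ester F4, and NaH/PhNTf2 its enol triflate F5. Negishi coupling with the Reformatsky reagent from dimethyl bromosuccinate (Zn; Pd2(dba)3, P(t-Bu)3) should give the triester F6. A normal Dieckmann closure (NaOMe, MeOH) should give the keto diester F7, and Krapcho decarboxylation (LiCl, wet DMSO, 130 °C) should return to the route at 8.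

Step 14. Hydride may add 1,2 to the C3 ketone, or hydride and methyl may be delivered with poor facial selectivity. The fallback sets out from 22. Dissolving-metal reduction (Zn dust, AcOH, THF, 25 °C) should give the saturated β-keto ester F8 under protonation control at C5. Methylation of its stabilised enolate (K2CO3, MeI, acetone) anti to the C10 substituent should return to the route at 23.

**Further compounds**
F1 | step 12 | sulfoxide of Michael adduct 15 | C=C1C[C@]23C[C@H]1CC[C@H]2C(C=O)C(C(C(=O)OC)C(=O)CCS(=O)c4ccccc4)[C@@H]3C(=O)OC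
F2 | step 12 | vinyl ketone from the sulfoxide | C=C1C[C@]23C[C@H]1CC[C@H]2C(C=O)C(C(C(=O)OC)C(=O)C=C)[C@@H]3C(=O)OC
F3 | step 12 | cis-fused (5α-H) ring A keto aldehyde: 4,5-dihydro-5-epi form of 21 | C=C1C[C@]23C[C@H]1CC[C@H]2[C@]1(C=O)CCC(=O)C(C(=O)OC)[C@@H]1[C@@H]3C(=O)OC
F4 | step 5 | methyl (4R)-2-oxo-4-[3-(trimethylsilyl)prop-1-en-2-yl]cyclohexane-1-carboxylate | O=C1C[C@H](C(=C)C[Si](C)(C)C)CCC1C(=O)OC
F5 | step 5 | enol triflate of the β-keto ester | COC(=O)C1=C(OS(=O)(=O)C(F)(F)F)C[C@H](C(=C)C[Si](C)(C)C)CC1
F6 | step 5 | triester from Negishi coupling: dimethyl 2-[2-(methoxycarbonyl)cyclohex-1-enyl]succinate bearing the C13 side chain | COC(=O)C1=C(C(CC(=O)OC)C(=O)OC)C[C@H](C(=C)C[Si](C)(C)C)CC1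
F7 | step 5 | dimethyl (6R)-3-oxo-6-[3-(trimethylsilyl)prop-1-en-2-yl]-2,3,4,5,6,7-hexahydro-1H-indene-1,2-dicarboxylate | COC(=O)C1C(C(=O)OC)C(=O)C2=C1C[C@H](C(=C)C[Si](C)(C)C)CC2
F8 | step 14 | 4,5-dihydro derivative of 22 (5β-H, C4 epimers) | C=C1C[C@]23C[C@H]1CC[C@H]2[C@]1(C(OC)OC)CCC(=O)C(C(=O)OC)[C@H]1[C@@H]3C(=O)OC
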